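**Plan**

- Retrosynthesis: the three phenols are masked as MOM ethers and C2–H as C2–SiMe3; ring C is then cut at O1–C2 and C3–C4.
- Enabling feature: ring C is a 4-pyranone with hydrogen on C2 and ring B on C3. C4, C4a, C8a and O1 therefore map onto a ring A salicylaldehyde, and C2–C3 onto an aryl(silyl)alkyne whose silyl group marks C2.
- Ring A: phloroglucinol is monosilylated, bis-MOM protected, lithiated between the MOM ethers and prenylated, desilylated and ortho-formylated. The symmetry of the phenol fixes the prenyl group at C6.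
- Ring B with its fused dimethylpyran (ring D): 2,4-dihydroxybenzaldehyde and 3-methylbut-2-enal give the chromene aldehyde, which is MOM-protected, homologated to the alkyne and C-silylated.
- The halves are joined and ring C closed in one rhodium-catalysed oxidative annulation. Fluoride (C2–Si) and then acid (MOM) release angustone B.
- Stereochemistry: the target has no stereocentre. The prenyl olefin comes intact from prenyl bromide and the ring D olefin is cis by ring constraint.

Key step: step 10

Assumption: in the annulation, rhodium is taken to end on the silyl-bearing alkyne carbon, as in related heteroannulations of aryl(silyl)alkynes; this orientation has not been confirmed for salicylaldehydes and is the main uncertainty of the route.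

**Route**

Step 1
Reactants: 1 phloroglucinol (benzene-1,3,5-triol)
Product: 2 5-{[tri(propan-2-yl)silyl]oxy}benzene-1,3-diol
Conditions: 1 (3 equiv, dried), i-Pr3SiCl (1 equiv), imidazole, DMF, 0 °C to rt
Reagents that add atoms: chlorotri(propan-2-yl)silane (TIPSCl), CC(C)[Si](Cl)(C(C)C)C(C)C
Why: Imidazole-promoted O-silylation of a phenol; the three hydroxyls are equivalent, so with the inexpensive triol in excess the monosilyl ether should dominate, and unreacted 1 is removed by aqueous washing.

Step 2
Reactants: 2 5-{[tri(propan-2-yl)silyl]oxy}benzene-1,3-diol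
Product: 3 [3,5-bis(methoxymethoxy)phenoxy]tri(propan-2-yl)silane
Conditions: MOMCl (2.5 equiv), i-Pr2NEt, CH2Cl2, 0 °C to rt
Reagents that add atoms: chloromethyl methyl ether (MOMCl), COCCl
Why: Base-mediated alkylation of both free phenols with the reactive α-chloro ether (MOM protection) should be exhaustive, and the hindered aryl TIPS ether is stable to the amine base.

Step 3
Reactants: 3 [3,5-bis(methoxymethoxy)phenoxy]tri(propan-2-yl)silane; 4 1-bromo-3-methylbut-2-ene (prenyl bromide)
Product: 6 [3,5-bis(methoxymethoxy)-4-(3-methylbut-2-en-1-yl)phenoxy]tri(propan-2-yl)silane, via aryllithium 5 (not isolated)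
Conditions: n-BuLi, THF, 0 °C; then CuI (10 mol %), 4, −78 °C to rt
Reagents that add atoms: none
Why: Directed ortho-metalation: the position flanked by two chelating MOM ethers is the most acidic and the bulky, weakly coordinating OTIPS group shields its own neighbours, so aryllithium 5 should form there alone, and copper-assisted SN2 displacement of the primary allylic bromide installs the prenyl group without allylic transposition.

Step 4
Reactants: 6 [3,5-bis(methoxymethoxy)-4-(3-methylbut-2-en-1-yl)phenoxy]tri(propan-2-yl)silane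
Product: 7 3,5-bis(methoxymethoxy)-4-(3-methylbut-2-en-1-yl)phenol
Conditions: Bu4NF, THF, 0 °C
Reagents that add atoms: none
Why: Fluoride cleaves the aryl O–Si bond (strong Si–F bond, good phenoxide leaving group) under conditions that leave the MOM ethers and the olefin untouched.

Step 5
Reactants: 7 3,5-bis(methoxymethoxy)-4-(3-methylbut-2-en-1-yl)phenol
Product: 9 2-hydroxy-4,6-bis(methoxymethoxy)-5-(3-methylbut-2-en-1-yl)benzaldehyde, via salicyl alcohol 8 (not isolated)
Conditions: MgCl2 (anhydrous), Et3N, (CH2O)n, MeCN, reflux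
Reagents that add atoms: formaldehyde (used as paraformaldehyde), C=O
Why: Magnesium-mediated ortho-formylation (Casnati–Skattebøl reaction): the magnesium phenoxide delivers formaldehyde to an ortho carbon to give salicyl alcohol 8, which a second formaldehyde oxidises by Oppenauer-type hydride transfer, and since both ortho positions of 7 are equivalent only one salicylaldehyde can form, with its free hydroxyl remote from the prenyl group.

Step 6
Reactants: 10 2,4-dihydroxybenzaldehyde; 11 3-methylbut-2-enal
Product: 13 5-hydroxy-2,2-dimethyl-2H-chromene-6-carbaldehyde, via dienone 12 (not isolated)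
Conditions: pyridine, 140 °C (sealed tube)
Reagents that add atoms: none
Why: Pyridine-mediated chromenylation: aldol-type attack of C3 (the carbon between the two hydroxyls) on the enal and loss of water give the ortho-quinone methide dienone 12, whose oxa-6π electrocyclisation closes ring D through the 4-oxygen, because the 2-hydroxyl is held in a hydrogen bond to the formyl group.

Step 7
Reactants: 13 5-hydroxy-2,2-dimethyl-2H-chromene-6-carbaldehyde
Product: 14 5-(methoxymethoxy)-2,2-dimethyl-2H-chromene-6-carbaldehyde
Conditions: MOMCl, i-Pr2NEt, CH2Cl2, 0 to 40 °C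
Reagents that add atoms: chloromethyl methyl ether (MOMCl), COCCl
Why: MOM protection of the hydrogen-bonded phenol by alkylation with the α-chloro ether under amine base, needed so that the later alkyne cannot cyclise onto a free ortho-hydroxyl.

Step 8
Reactants: 14 5-(methoxymethoxy)-2,2-dimethyl-2H-chromene-6-carbaldehyde
Product: 15 6-ethynyl-5-(methoxymethoxy)-2,2-dimethyl-2H-chromene
Conditions: dimethyl (1-diazo-2-oxopropyl)phosphonate, K2CO3, MeOH, rt
Reagents that add atoms: dimethyl (1-diazo-2-oxopropyl)phosphonate (Ohira–Bestmann reagent), COP(=O)(OC)C(=[N+]=[N-])C(C)=O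
Why: Ohira–Bestmann (Seyferth–Gilbert) homologation: methanolysis of the reagent gives the diazomethylphosphonate anion, which olefinates the aldehyde to a diazoalkene that loses nitrogen and rearranges by 1,2-hydride shift to the terminal alkyne, under conditions mild enough for the MOM ether and the chromene.

Step 9
Reactants: 15 6-ethynyl-5-(methoxymethoxy)-2,2-dimethyl-2H-chromene
Product: 17 {[5-(methoxymethoxy)-2,2-dimethyl-2H-chromen-6-yl]ethynyl}(trimethyl)silane, via alkynyllithium 16 (not isolated)
Conditions: n-BuLi (1.05 equiv), THF, −78 °C; then Me3SiCl, −78 °C to rt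
Reagents that add atoms: chlorotrimethylsilane, C[Si](C)(C)Cl
Why: Deprotonation of the terminal alkyne, by far the most acidic C–H bond, and trapping of alkynyllithium 16 with the silyl chloride gives the C-silylated alkyne.

Step 10
Reactants: 9 2-hydroxy-4,6-bis(methoxymethoxy)-5-(3-methylbut-2-en-1-yl)benzaldehyde; 17 {[5-(methoxymethoxy)-2,2-dimethyl-2H-chromen-6-yl]ethynyl}(trimethyl)silane
Product: 18 5,7-bis(methoxymethoxy)-3-[5-(methoxymethoxy)-2,2-dimethyl-2H-chromen-6-yl]-6-(3-methylbut-2-en-1-yl)-2-(trimethylsilyl)-4H-chromen-4-one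
Conditions: [RhCl2(C5Me5)]2 (2.5 mol %), Cu(OAc)2 (anhydrous, 2.2 equiv), toluene, 100 °C, N2
Reagents that add atoms: none
Why: Acetate exchange gives a (C5Me5)Rh diacetate of trivalent rhodium, the phenoxide of 9 binds it and acetate-assisted cleavage of the formyl C–H bond gives a five-membered acyl rhodacycle; alkyne 17 then inserts into the Rh–acyl bond (new C3–C4 bond) with rhodium on the silyl-bearing carbon, and the resulting seven-membered oxarhodacycle undergoes C–O reductive elimination (new O1–C2 bond) to release 18 and monovalent rhodium, which two equivalents of Cu(OAc)2 reoxidise. The closest known reaction type is the rhodium-catalysed, copper-mediated oxidative coupling of salicylaldehydes with internal alkynes to 2,3-disubstituted chromones, and the orientation expected for an aryl(silyl)alkyne follows that of Larock-type heteroannulations, in which the silyl group ends up next to the heteroatom. Ring C, the six-membered 4-pyranone, closes by a formal oxidative [4+2] annulation in which C4, C4a, C8a and O1 of the aldehyde join the two alkyne carbons, the ring-forming event being C–O reductive elimination from the seven-membered metallacycle. No stereocentre is formed. The step needs regioselective insertion, which the preference of the metal for the α-silyl carbon and the size of SiMe3 (kept away from the forming C–C bond) should secure, and it needs a single chelation site, which 9 provides because only the hydroxyl remote from the prenyl group is free, so the prenyl group ends on C6. The trisubstituted prenyl olefin and the ring-bound cis olefin are poorer ligands than the alkyne and neither can reach the acyl–rhodium bond intramolecularly, so both should remain untouched.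

Step 11
Reactants: 18 5,7-bis(methoxymethoxy)-3-[5-(methoxymethoxy)-2,2-dimethyl-2H-chromen-6-yl]-6-(3-methylbut-2-en-1-yl)-2-(trimethylsilyl)-4H-chromen-4-one
Product: 19 5,7-bis(methoxymethoxy)-3-[5-(methoxymethoxy)-2,2-dimethyl-2H-chromen-6-yl]-6-(3-methylbut-2-en-1-yl)-4H-chromen-4-one
Conditions: Bu4NF (1 M in THF, wet), THF, 0 °C to rt
Reagents that add atoms: none
Why: Fluoride-induced protodesilylation: attack of fluoride at silicon releases an sp2 carbanion at C2 that is stabilised by the adjacent ring oxygen and the electron-poor pyranone (C2 of chromones is readily metalated) and is protonated by water in the reagent, as in the desilylation of 2-silylbenzofurans and 2-silylindoles made by silylalkyne heteroannulation.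

Step 12
Reactants: 19 5,7-bis(methoxymethoxy)-3-[5-(methoxymethoxy)-2,2-dimethyl-2H-chromen-6-yl]-6-(3-methylbut-2-en-1-yl)-4H-chromen-4-one
Product: 20 angustone B, 5,7-dihydroxy-3-(5-hydroxy-2,2-dimethyl-2H-chromen-6-yl)-6-(3-methylbut-2-en-1-yl)-4H-chromen-4-one
Conditions: 3 M aq HCl, MeOH, 50 °C, short reaction time
Reagents that add atoms: none
Why: Acid-catalysed acetal exchange with methanol cleaves the three aryl MOM ethers as dimethoxymethane, a deprotection routinely applied to prenylated isoflavone MOM ethers, the short time at moderate temperature being chosen to spare the prenyl group and the chromene.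

**Compound list**

1 | phloroglucinol (benzene-1,3,5-triol) | Oc1cc(O)cc(O)c1 | starting material
2 | 5-{[tri(propan-2-yl)silyl]oxy}benzene-1,3-diol | CC(C)[Si](Oc1cc(O)cc(O)c1)(C(C)C)C(C)C | intermediate
3 | [3,5-bis(methoxymethoxy)phenoxy]tri(propan-2-yl)silane | COCOc1cc(OCOC)cc(O[Si](C(C)C)(C(C)C)C(C)C)c1 | intermediate
4 | 1-bromo-3-methylbut-2-ene (prenyl bromide) | CC(C)=CCBr | starting material
5 | [2,6-bis(methoxymethoxy)-4-{[tri(propan-2-yl)silyl]oxy}phenyl]lithium (not isolated) | [Li]c1c(OCOC)cc(O[Si](C(C)C)(C(C)C)C(C)C)cc1OCOC | intermediate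
6 | [3,5-bis(methoxymethoxy)-4-(3-methylbut-2-en-1-yl)phenoxy]tri(propan-2-yl)silane | CC(C)=CCc1c(OCOC)cc(O[Si](C(C)C)(C(C)C)C(C)C)cc1OCOC | intermediate
7 | 3,5-bis(methoxymethoxy)-4-(3-methylbut-2-en-1-yl)phenol | CC(C)=CCc1c(OCOC)cc(O)cc1OCOC | intermediate
8 | 2-(hydroxymethyl)-3,5-bis(methoxymethoxy)-4-(3-methylbut-2-en-1-yl)phenol (not isolated) | CC(C)=CCc1c(OCOC)cc(O)c(CO)c1OCOC | intermediate
9 | 2-hydroxy-4,6-bis(methoxymethoxy)-5-(3-methylbut-2-en-1-yl)benzaldehyde | CC(C)=CCc1c(OCOC)cc(O)c(C=O)c1OCOC | intermediate
10 | 2,4-dihydroxybenzaldehyde | O=Cc1ccc(O)cc1O | starting material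
11 | 3-methylbut-2-enal | CC(C)=CC=O | starting material
12 | 2-hydroxy-3-(3-methylbut-2-en-1-ylidene)-4-oxocyclohexa-1,5-diene-1-carbaldehyde, side-chain vinyl group cis to the ring ketone (not isolated) | O=CC1=C(O)/C(=C/C=C(C)C)C(=O)C=C1 | intermediate
13 | 5-hydroxy-2,2-dimethyl-2H-chromene-6-carbaldehyde | CC1(C)C=Cc2c(O1)ccc(C=O)c2O | intermediate
14 | 5-(methoxymethoxy)-2,2-dimethyl-2H-chromene-6-carbaldehyde | CC1(C)C=Cc2c(O1)ccc(C=O)c2OCOC | intermediate
15 | 6-ethynyl-5-(methoxymethoxy)-2,2-dimethyl-2H-chromene | CC1(C)C=Cc2c(O1)ccc(C#C)c2OCOC | intermediate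
16 | {[5-(methoxymethoxy)-2,2-dimethyl-2H-chromen-6-yl]ethynyl}lithium (not isolated) | CC1(C)C=Cc2c(O1)ccc(C#C[Li])c2OCOC | intermediate
17 | {[5-(methoxymethoxy)-2,2-dimethyl-2H-chromen-6-yl]ethynyl}(trimethyl)silane | CC1(C)C=Cc2c(O1)ccc(C#C[Si](C)(C)C)c2OCOC | intermediate
18 | 5,7-bis(methoxymethoxy)-3-[5-(methoxymethoxy)-2,2-dimethyl-2H-chromen-6-yl]-6-(3-methylbut-2-en-1-yl)-2-(trimethylsilyl)-4H-chromen-4-one | CC(C)=CCc1c(OCOC)cc2oc([Si](C)(C)C)c(-c3ccc4c(c3OCOC)C=CC(C)(C)O4)c(=O)c2c1OCOC | intermediate
19 | 5,7-bis(methoxymethoxy)-3-[5-(methoxymethoxy)-2,2-dimethyl-2H-chromen-6-yl]-6-(3-methylbut-2-en-1-yl)-4H-chromen-4-one | CC(C)=CCc1c(OCOC)cc2occ(-c3ccc4c(c3OCOC)C=CC(C)(C)O4)c(=O)c2c1OCOC | intermediate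
20 | angustone B | CC(C)=CCc1c(O)cc2occ(-c3ccc4c(c3O)C=CC(C)(C)O4)c(=O)c2c1O | target

**Step count and risks**

Total step count: 12. Longest linear sequence: 8 steps (steps 1–5, then 10–12, from phloroglucinol); the ring B branch is steps 6–9.

Steps most likely to fail:

1. Step 10. The alkyne may insert in the opposite sense so that ring B ends on C2, the acyl–rhodium intermediate may lose CO, or the copper salt may cleave the alkynyl C–Si bond and homocouple the alkyne before insertion. The fallback is the classical deoxybenzoin route, which sets out from 15 and 6 and comes back at 19, bypassing 18 and step 11. Hydroboration of 15 with dicyclohexylborane should give the (E)-alkenylborane F1, which NaBO3·4H2O oxidises to [5-(methoxymethoxy)-2,2-dimethyl-2H-chromen-6-yl]acetaldehyde F2. Silyl ether 6 is lithiated with n-BuLi/TMEDA at its only remaining ring position, next to a MOM ether, to give aryllithium F3, which is added to F2 at −78 °C to give the racemic carbinol F4. Dess–Martin periodinane oxidises F4 to ketone F5, and Bu4NF frees the phenol to give the 2-hydroxydeoxybenzoin F6. Heating F6 with N,N-dimethylformamide dimethyl acetal forms enaminone F7, which closes ring C by addition of the phenol and loss of dimethylamine to give 19.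

2. Step 11. Fluoride or adventitious hydroxide may add to C2 of the pyranone and open ring C, or C–Si cleavage may stall. The fallback inverts the order of the last two operations; it sets out from 18 and comes back at 20. Treatment of 18 with 3 M HCl in MeOH removes the MOM ethers first and should give 2-(trimethylsilyl)angustone B F8. Excess Bu4NF then converts F8 into its phenoxide, whose 7-oxido group donates into the pyranone and suppresses nucleophilic ring opening, so that fluoride can cleave the C2–Si bond and give 20 directly.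

3. Step 12. Brønsted acid may protonate the prenyl olefin and cyclise it onto the flanking 5- or 7-hydroxyl (chroman formation), or may hydrate the chromene. The fallback is a non-protic trans-protection; it sets out from 19 and comes back at 20. Me3SiOTf with 2,2'-bipyridyl in CH2Cl2 at 0 °C converts aryl MOM ethers into aryl silyl ethers and should give the tris(trimethylsilyl) ether of angustone B F9, which water hydrolyses to 20 at neutral pH.

**Further compounds**

F1 | step 10 | dicyclohexyl{(E)-2-[5-(methoxymethoxy)-2,2-dimethyl-2H-chromen-6-yl]ethenyl}borane | CC1(C)C=Cc2c(O1)ccc(/C=C/B(C3CCCCC3)C3CCCCC3)c2OCOC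
F2 | step 10 | [5-(methoxymethoxy)-2,2-dimethyl-2H-chromen-6-yl]acetaldehyde | CC1(C)C=Cc2c(O1)ccc(CC=O)c2OCOC
F3 | step 10 | [2,4-bis(methoxymethoxy)-3-(3-methylbut-2-en-1-yl)-6-{[tri(propan-2-yl)silyl]oxy}phenyl]lithium | CC(C)=CCc1c(OCOC)cc(O[Si](C(C)C)(C(C)C)C(C)C)c([Li])c1OCOC
F4 | step 10 | 1-[2,4-bis(methoxymethoxy)-3-(3-methylbut-2-en-1-yl)-6-{[tri(propan-2-yl)silyl]oxy}phenyl]-2-[5-(methoxymethoxy)-2,2-dimethyl-2H-chromen-6-yl]ethanol (racemic) | CC(C)=CCc1c(OCOC)cc(O[Si](C(C)C)(C(C)C)C(C)C)c(C(O)Cc2ccc3OC(C)(C)C=Cc3c2OCOC)c1OCOC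
F5 | step 10 | 1-[2,4-bis(methoxymethoxy)-3-(3-methylbut-2-en-1-yl)-6-{[tri(propan-2-yl)silyl]oxy}phenyl]-2-[5-(methoxymethoxy)-2,2-dimethyl-2H-chromen-6-yl]ethanone | CC(C)=CCc1c(OCOC)cc(O[Si](C(C)C)(C(C)C)C(C)C)c(C(=O)Cc2ccc3OC(C)(C)C=Cc3c2OCOC)c1OCOC
F6 | step 10 | 1-[6-hydroxy-2,4-bis(methoxymethoxy)-3-(3-methylbut-2-en-1-yl)phenyl]-2-[5-(methoxymethoxy)-2,2-dimethyl-2H-chromen-6-yl]ethanone | CC(C)=CCc1c(OCOC)cc(O)c(C(=O)Cc2ccc3OC(C)(C)C=Cc3c2OCOC)c1OCOC
F7 | step 10 | 3-(dimethylamino)-1-[6-hydroxy-2,4-bis(methoxymethoxy)-3-(3-methylbut-2-en-1-yl)phenyl]-2-[5-(methoxymethoxy)-2,2-dimethyl-2H-chromen-6-yl]prop-2-en-1-one (olefin geometry not defined) | CC(C)=CCc1c(OCOC)cc(O)c(C(=O)C(=CN(C)C)c2ccc3OC(C)(C)C=Cc3c2OCOC)c1OCOC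
F8 | step 11 | 2-(trimethylsilyl)angustone B, 5,7-dihydroxy-3-(5-hydroxy-2,2-dimethyl-2H-chromen-6-yl)-6-(3-methylbut-2-en-1-yl)-2-(trimethylsilyl)-4H-chromen-4-one | CC(C)=CCc1c(O)cc2oc([Si](C)(C)C)c(-c3ccc4c(c3O)C=CC(C)(C)O4)c(=O)c2c1O
F9 | step 12 | angustone B tris(trimethylsilyl) ether | CC(C)=CCc1c(O[Si](C)(C)C)cc2occ(-c3ccc4c(c3O[Si](C)(C)C)C=CC(C)(C)O4)c(=O)c2c1O[Si](C)(C)C
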